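**Plan**

Numbering: C22 chain; C1 = lactone carbonyl, C7 = lactone carbinol carbon, C8/C10 = cyclopropane CH, C9 = cyclopropane CH2, C11 and C14 = carbinols.
Cuts: (a) C11–C12, giving cyclopropanecarbaldehyde 13 (fragment A, C1–C11) and alkyne 20 (fragment B, C12–C22); (b) C3–C4 of the oxocan-2-one, which is traced back by a two-carbon ring contraction to six-membered lactol 10 of vinyl ketone 9, i.e. to δ-lactone 7 plus a vinyl group; (c) C7–C8 and the two cyclopropane bonds to C9, giving an alkyne, an aldehyde and CH2I2.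
Enabling feature: C1 and C4 are 1,4-related through C2–C3, so C1 can first be bonded to C4 inside a six-membered hemiketal ring (O, C1, C4, C5, C6, C7) that carries C2=C3 as a vinyl group. Homolysis of C1–C4 from the hemiketal oxygen then leaves an acrylate ester on the C7 oxygen and a C4 radical that closes the eight-membered ring onto C3.
Forward order: cyclopropane (step 1), six-membered lactone (step 2), ring expansion to the eight-membered lactone (step 4), union of the fragments at C11–C12 (step 10).
Stereochemistry: C7 from (−)-MIB-catalysed alkenylzinc addition; C8/C10 from the C7-alkoxide-directed Simmons–Smith reaction of an E-alkene; C14 from (R)-BINOL/Ti(OiPr)4-catalysed alkynylation; C11 from (+)-MIB-catalysed alkenylzinc addition; the Z,Z-diene from commercial dienol 14; the E-alkene from syn hydroboration.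

Key step: step 4

Assumption: δ-hydroxy vinyl ketone 9 is taken to interconvert rapidly with its six-membered lactol 10 under the mildly basic conditions of step 4; 9 is written as the isolated tautomer.

Step 1
Reactants: 1 3,3-diethoxyprop-1-yne; 2 ethyl 5-oxopentanoate
Product: 6 ethyl (5R)-5-[(1R,2R)-2-(diethoxymethyl)cyclopropyl]-5-hydroxypentanoate, via alkenylborane 3 (not isolated), via alkenylzinc 4 (not isolated), via allylic zinc alkoxide 5 (not isolated)
Conditions: 1, Cy2BH, toluene, 0 °C to rt; Et2Zn, (−)-MIB (4 mol%), −78 to −10 °C, then 2 by slow addition; then Et2Zn, CH2I2, CH2Cl2, 0 °C to rt, dark; aq NH4Cl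
Reagents that add atoms: diiodomethane (ICI)
Why: Tandem asymmetric vinylation/directed cyclopropanation: syn hydroboration gives the E-alkenylborane, boron-to-zinc exchange and (2S)-(−)-3-exo-morpholinoisoborneol-catalysed addition to the Si face of 2 should set C7 as R, and the allylic zinc alkoxide then directs the Simmons–Smith (Furukawa) methylene transfer to the alkene face syn to oxygen in the A1,3-minimised conformer, which should set C8 and C10 (both R, trans from the E-alkene).

Step 2
Reactants: 6 ethyl (5R)-5-[(1R,2R)-2-(diethoxymethyl)cyclopropyl]-5-hydroxypentanoate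
Product: 7 (6R)-6-[(1R,2R)-2-(diethoxymethyl)cyclopropyl]oxan-2-one
Conditions: PPTS (10 mol%), 4 Å molecular sieves, benzene, 50 °C
Reagents that add atoms: none
Why: Acid-catalysed lactonisation of a δ-hydroxy ester (6-exo-trig), in which the ethanol released matches the acetal alkoxy groups so the acetal cannot scramble and no stereocentre is touched.

Step 3
Reactants: 7 (6R)-6-[(1R,2R)-2-(diethoxymethyl)cyclopropyl]oxan-2-one
Product: 9 (7R)-7-[(1R,2R)-2-(diethoxymethyl)cyclopropyl]-7-hydroxyhept-1-en-3-one, via magnesium lactolate 8 (not isolated)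
Conditions: CH2=CHMgBr (1.1 equiv), THF, −78 °C; aq NH4Cl at −78 °C; used without storage
Reagents that add atoms: vinylmagnesium bromide (C=C[Mg]Br)
Why: Mono-addition of a Grignard reagent to a lactone, in which the tetrahedral magnesium lactolate persists at −78 °C and collapses only on work-up, so that a second addition should be avoided.

Step 4
Reactants: 9 (7R)-7-[(1R,2R)-2-(diethoxymethyl)cyclopropyl]-7-hydroxyhept-1-en-3-one
Product: 12 (8R)-8-[(1R,2R)-2-(diethoxymethyl)cyclopropyl]oxocan-2-one, via lactol tautomer 10 (not isolated), via acrylate-tethered alkyl radical 11 (not isolated)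
Conditions: [Ir(dF(CF3)ppy)2(5,5'-d(CF3)bpy)]PF6 (2 mol%), Bu4N[(BuO)2PO2] (25 mol%), PhCF3 (0.003 M), blue LEDs, rt, degassed
Reagents that add atoms: none
Why: Proposed new method: Under blue light the excited trivalent iridium complex and the phosphate base remove the O–H hydrogen of lactol 10 by proton-coupled electron transfer, the hemiketal alkoxy radical cleaves the ring bond C1–C4 by β-scission to give radical 11 (an acrylate ester on the C7 oxygen and a primary radical at C4), this radical adds to the acrylate terminus C3, and the resulting α-ester radical at C2 is reduced by the divalent iridium state and protonated, so that the whole is a redox-neutral isomerisation of 9 into 12. The closest known reaction types are the photocatalytic n to n+2 ring expansion of 1-vinylcycloalkanols by the same scission/re-addition sequence, the alkoxy-radical fragmentation of lactols to ω-functionalised esters, and the 8-endo cyclisation of ester-tethered radicals to heptanolides; new here is the use of a vinyl lactol, so that the ring that grows is a lactone. The six-membered hemiketal ring is opened and the oxocan-2-one is closed in the 8-endo-trig mode, which the s-trans ester geometry of the tether can accommodate at the long forming C3–C4 bond, whereas the 7-exo alternative would attack the α-carbon of the acrylate and is electronically disfavoured. No stereocentre is formed: C7 keeps its configuration because its C–O bond is never broken, and the cyclopropane is not opened because the radical at C4 is three bonds away from it. The step needs (a) scission of C1–C4 and not of C1–vinyl, secured because only this path gives an alkyl radical and a conjugated ester, (b) funnelling of the open hydroxy enone through its minor lactol tautomer, secured by base-mediated ring–chain equilibration and because an alkoxy radical formed at the C7 hydroxyl of the open form has no comparably fast exit and should be returned by back electron–proton transfer, and (c) cyclisation in preference to intermolecular Giese addition to the vinyl ketone of a second molecule, secured by high dilution.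

Step 5
Reactants: 12 (8R)-8-[(1R,2R)-2-(diethoxymethyl)cyclopropyl]oxocan-2-one
Product: 13 (1R,2R)-2-[(2R)-8-oxooxocan-2-yl]cyclopropane-1-carbaldehyde
Conditions: PPTS (20 mol%), acetone/H2O (10:1), 40 °C
Reagents that add atoms: water (O)
Why: Mild acid-catalysed acetal hydrolysis, which the eight-membered lactone should tolerate and which leaves the trans (thermodynamic) cyclopropane aldehyde unchanged.

Step 6
Reactants: 14 (3Z,6Z)-nona-3,6-dien-1-ol
Product: 15 (3Z,6Z)-nona-3,6-dienal
Conditions: Dess–Martin periodinane, NaHCO3, CH2Cl2, 0 °C; used crude at once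
Reagents that add atoms: none
Why: Dess–Martin oxidation under bicarbonate buffering, chosen because it is neutral and fast enough to keep the β,γ-double bond from moving into conjugation.

Step 7
Reactants: 15 (3Z,6Z)-nona-3,6-dienal; 16 ethynyl(trimethyl)silane
Product: 18 (3S,5Z,8Z)-1-(trimethylsilyl)undeca-5,8-dien-1-yn-3-ol, via alkynylzinc 17 (not isolated)
Conditions: 16, Et2Zn, Cy2NH (5 mol%), (R)-BINOL (30 mol%), Et2O, rt; Ti(OiPr)4 (0.8 equiv); then 15 by slow addition, 0 °C to rt; aq NH4Cl
Reagents that add atoms: none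
Why: Catalytic asymmetric alkynylzinc addition to an aldehyde under BINOL/Ti(OiPr)4 control, with (R)-BINOL selected as the antipode expected to deliver the alkynyl group to the Re face and so give the 3S carbinol (C14).

Step 8
Reactants: 18 (3S,5Z,8Z)-1-(trimethylsilyl)undeca-5,8-dien-1-yn-3-ol
Product: 19 tert-butyl(dimethyl){[(3S,5Z,8Z)-1-(trimethylsilyl)undeca-5,8-dien-1-yn-3-yl]oxy}silane
Conditions: TBSCl, imidazole, DMF, 0 °C to rt
Reagents that add atoms: tert-butyldimethylsilyl chloride (CC(C)(C)[Si](C)(C)Cl)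
Why: Standard silylation of a secondary alcohol, which protects C14–OH against the borane and zinc reagents of step 10.

Step 9
Reactants: 19 tert-butyl(dimethyl){[(3S,5Z,8Z)-1-(trimethylsilyl)undeca-5,8-dien-1-yn-3-yl]oxy}silane
Product: 20 tert-butyl(dimethyl)[(3S,5Z,8Z)-undeca-5,8-dien-1-yn-3-yloxy]silane
Conditions: K2CO3 (0.2 equiv), MeOH, 0 °C to rt
Reagents that add atoms: none
Why: Methanolysis of the alkynyl C–Si bond, which is far faster than cleavage of the secondary silyl ether under these conditions.

Step 10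
Reactants: 20 tert-butyl(dimethyl)[(3S,5Z,8Z)-undeca-5,8-dien-1-yn-3-yloxy]silane; 13 (1R,2R)-2-[(2R)-8-oxooxocan-2-yl]cyclopropane-1-carbaldehyde
Product: 23 (8R)-8-{(1R,2R)-2-[(1R,2E,4S,6Z,9Z)-4-(tert-butyldimethylsilyloxy)-1-hydroxydodeca-2,6,9-trien-1-yl]cyclopropyl}oxocan-2-one, via alkenylborane 21 (not isolated), via alkenylzinc 22 (not isolated)
Conditions: 20 (1.5 equiv), Cy2BH, toluene, 0 °C to rt; Et2Zn, −78 °C; (+)-MIB (10 mol%); 13 by slow addition, −10 °C; aq NH4Cl
Reagents that add atoms: none
Why: Hydroboration of the terminal alkyne (faster than that of the cis-disubstituted alkenes) fixes the E geometry, and boron-to-zinc exchange followed by (2R)-(+)-3-exo-morpholinoisoborneol-catalysed alkenylzinc addition to the Re face of 13 should set C11 as R under catalyst control while the lactone is untouched by the organozinc.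

Step 11
Reactants: 23 (8R)-8-{(1R,2R)-2-[(1R,2E,4S,6Z,9Z)-4-(tert-butyldimethylsilyloxy)-1-hydroxydodeca-2,6,9-trien-1-yl]cyclopropyl}oxocan-2-one
Product: 24 (8R)-8-{(1R,2R)-2-[(1R,2E,4S,6Z,9Z)-1,4-dihydroxydodeca-2,6,9-trien-1-yl]cyclopropyl}oxocan-2-one
Conditions: Bu4NF, AcOH (1:1), THF, 0 °C to rt
Reagents that add atoms: none
Why: Buffered fluoride desilylation, chosen over acid because the C11 carbinol is both allylic and cyclopropylcarbinylic and because buffering protects the lactone.

**Compound list**

1 | 3,3-diethoxyprop-1-yne | C#CC(OCC)OCC | starting material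
2 | ethyl 5-oxopentanoate | CCOC(=O)CCCC=O | starting material
3 | dicyclohexyl[(E)-3,3-diethoxyprop-1-en-1-yl]borane | CCOC(OCC)/C=C/B(C1CCCCC1)C1CCCCC1 | intermediate
4 | ethyl[(E)-3,3-diethoxyprop-1-en-1-yl]zinc | CCOC(OCC)/C=C/[Zn]CC | intermediate
5 | ethylzinc alkoxide of ethyl (5R,6E)-8,8-diethoxy-5-hydroxyoct-6-enoate | CCOC(OCC)/C=C/[C@H](O[Zn]CC)CCCC(=O)OCC | intermediate
6 | ethyl (5R)-5-[(1R,2R)-2-(diethoxymethyl)cyclopropyl]-5-hydroxypentanoate | CCOC(OCC)[C@@H]1C[C@H]1[C@H](O)CCCC(=O)OCC | intermediate
7 | (6R)-6-[(1R,2R)-2-(diethoxymethyl)cyclopropyl]oxan-2-one | CCOC(OCC)[C@@H]1C[C@H]1[C@H]1CCCC(=O)O1 | intermediate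
8 | bromomagnesium (6R)-6-[(1R,2R)-2-(diethoxymethyl)cyclopropyl]-2-ethenyloxan-2-olate | CCOC(OCC)[C@@H]1C[C@H]1[C@H]1CCCC(C=C)(O[Mg]Br)O1 | intermediate
9 | (7R)-7-[(1R,2R)-2-(diethoxymethyl)cyclopropyl]-7-hydroxyhept-1-en-3-one | CCOC(OCC)[C@@H]1C[C@H]1[C@H](O)CCCC(=O)C=C | intermediate
10 | (6R)-6-[(1R,2R)-2-(diethoxymethyl)cyclopropyl]-2-ethenyloxan-2-ol (both anomers) | CCOC(OCC)[C@@H]1C[C@H]1[C@H]1CCCC(O)(C=C)O1 | intermediate
11 | (4R)-4-(acryloyloxy)-4-[(1R,2R)-2-(diethoxymethyl)cyclopropyl]butyl radical | CCOC(OCC)[C@@H]1C[C@H]1[C@H](OC(=O)C=C)CC[CH2] | intermediate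
12 | (8R)-8-[(1R,2R)-2-(diethoxymethyl)cyclopropyl]oxocan-2-one | CCOC(OCC)[C@@H]1C[C@H]1[C@H]1CCCCCC(=O)O1 | intermediate
13 | (1R,2R)-2-[(2R)-8-oxooxocan-2-yl]cyclopropane-1-carbaldehyde | O=C[C@@H]1C[C@H]1[C@H]1CCCCCC(=O)O1 | intermediate
14 | (3Z,6Z)-nona-3,6-dien-1-ol | CC/C=C\C/C=C\CCO | starting material
15 | (3Z,6Z)-nona-3,6-dienal | CC/C=C\C/C=C\CC=O | intermediate
16 | ethynyl(trimethyl)silane | C#C[Si](C)(C)C | starting material
17 | ethyl[(trimethylsilyl)ethynyl]zinc | CC[Zn]C#C[Si](C)(C)C | intermediate
18 | (3S,5Z,8Z)-1-(trimethylsilyl)undeca-5,8-dien-1-yn-3-ol | CC/C=C\C/C=C\C[C@H](O)C#C[Si](C)(C)C | intermediate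
19 | tert-butyl(dimethyl){[(3S,5Z,8Z)-1-(trimethylsilyl)undeca-5,8-dien-1-yn-3-yl]oxy}silane | CC/C=C\C/C=C\C[C@H](O[Si](C)(C)C(C)(C)C)C#C[Si](C)(C)C | intermediate
20 | tert-butyl(dimethyl)[(3S,5Z,8Z)-undeca-5,8-dien-1-yn-3-yloxy]silane | CC/C=C\C/C=C\C[C@H](O[Si](C)(C)C(C)(C)C)C#C | intermediate
21 | dicyclohexyl[(1E,3S,5Z,8Z)-3-(tert-butyldimethylsilyloxy)undeca-1,5,8-trien-1-yl]borane | CC/C=C\C/C=C\C[C@H](O[Si](C)(C)C(C)(C)C)/C=C/B(C1CCCCC1)C1CCCCC1 | intermediate
22 | ethyl[(1E,3S,5Z,8Z)-3-(tert-butyldimethylsilyloxy)undeca-1,5,8-trien-1-yl]zinc | CC/C=C\C/C=C\C[C@H](O[Si](C)(C)C(C)(C)C)/C=C/[Zn]CC | intermediate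
23 | (8R)-8-{(1R,2R)-2-[(1R,2E,4S,6Z,9Z)-4-(tert-butyldimethylsilyloxy)-1-hydroxydodeca-2,6,9-trien-1-yl]cyclopropyl}oxocan-2-one | CC/C=C\C/C=C\C[C@H](O[Si](C)(C)C(C)(C)C)/C=C/[C@@H](O)[C@@H]1C[C@H]1[C@H]1CCCCCC(=O)O1 | intermediate
24 | (8R)-8-{(1R,2R)-2-[(1R,2E,4S,6Z,9Z)-1,4-dihydroxydodeca-2,6,9-trien-1-yl]cyclopropyl}oxocan-2-one | CC/C=C\C/C=C\C[C@H](O)/C=C/[C@@H](O)[C@@H]1C[C@H]1[C@H]1CCCCCC(=O)O1 | target

**Step count**

Total: 11 steps. Longest linear sequence: 7 steps (steps 1 to 5, then 10 and 11).

**Steps most likely to fail, with fallbacks**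

Step 4 (proposed new method). The C4 radical may be lost by hydrogen abstraction or by intermolecular addition to the vinyl ketone of a second molecule before the slow 8-endo closure. The lactol population may also be too small to drain the open hydroxy enone, and the enone may polymerise under irradiation. The fallback leaves the radical ring expansion for a classical lactonisation and sets out from δ-lactone 7. Reduction with iBu2AlH (CH2Cl2, −78 °C) would give the lactol (6R)-6-[(1R,2R)-2-(diethoxymethyl)cyclopropyl]oxan-2-ol F1. Wittig reaction of its open form with methyl (triphenylphosphoranylidene)acetate (toluene, 60 °C, no added base, to avoid oxa-Michael closure to a tetrahydropyran) would give the enoate methyl (2E,7R)-7-[(1R,2R)-2-(diethoxymethyl)cyclopropyl]-7-hydroxyhept-2-enoate F2. Hydrogenation of its C2=C3 bond (H2 over zerovalent Pd on carbon, EtOAc) would give methyl (7R)-7-[(1R,2R)-2-(diethoxymethyl)cyclopropyl]-7-hydroxyheptanoate F3. Saponification (LiOH, THF/H2O, acidification only to pH 5) would give the seco acid (7R)-7-[(1R,2R)-2-(diethoxymethyl)cyclopropyl]-7-hydroxyheptanoic acid F4. Shiina macrolactonisation (2-methyl-6-nitrobenzoic anhydride, DMAP, toluene, high dilution) would close the C1–O bond and return to oxocanone 12.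

Step 7. The β,γ-unsaturated aldehyde may isomerise into conjugation or undergo aldol self-condensation under the amine/titanium conditions, and facial selectivity with an unbranched aldehyde may be insufficient. The fallback replaces the catalytic asymmetric addition by a resolution and sets out from aldehyde 15. Fast addition of HC≡CMgBr (THF, −78 °C) would give racemic (5Z,8Z)-undeca-5,8-dien-1-yn-3-ol F5. Lipase-catalysed acylation (Burkholderia cepacia lipase, vinyl acetate, hexane) should, by the empirical size rule for secondary alcohols (ethynyl as the medium group), acylate the S enantiomer to (3S,5Z,8Z)-undeca-5,8-dien-1-yn-3-yl acetate F6, which is separated from the unreacted R alcohol. Methanolysis (K2CO3, MeOH) would give (3S,5Z,8Z)-undeca-5,8-dien-1-yn-3-ol F7, and silylation (TBSCl, imidazole, DMF) returns to alkyne 20.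

Step 10. Catalyst control at C11 may be eroded if the ligand and the neighbouring C10 stereocentre are mismatched; ethyl transfer from Et2Zn and hydroboration of the skipped diene are lesser process risks. The fallback sets C11 by reduction instead of by C–C bond formation and sets out from aldehyde 13 and alkyne 20. Alkenylzinc 22, generated as before and added with achiral 2-(dimethylamino)ethanol as promoter, would give the C11-epimeric mixture (8R)-8-{(1R,2R)-2-[(2E,4S,6Z,9Z)-4-(tert-butyldimethylsilyloxy)-1-hydroxydodeca-2,6,9-trien-1-yl]cyclopropyl}oxocan-2-one F8. Dess–Martin oxidation (NaHCO3, CH2Cl2) would give the enone (8R)-8-{(1R,2R)-2-[(2E,4S,6Z,9Z)-4-(tert-butyldimethylsilyloxy)dodeca-2,6,9-trienoyl]cyclopropyl}oxocan-2-one F9. Corey–Bakshi–Shibata reduction with the 2-methyl-oxazaborolidine (enantiomer chosen for the drawn C11 configuration) and catecholborane (toluene, −78 °C; alkenyl taken as the large group) should then give the 11R alcohol and return to 23.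

Further compounds
F1 | step 4 | (6R)-6-[(1R,2R)-2-(diethoxymethyl)cyclopropyl]oxan-2-ol | CCOC(OCC)[C@@H]1C[C@H]1[C@H]1CCCC(O)O1
F2 | step 4 | methyl (2E,7R)-7-[(1R,2R)-2-(diethoxymethyl)cyclopropyl]-7-hydroxyhept-2-enoate | CCOC(OCC)[C@@H]1C[C@H]1[C@H](O)CCC/C=C/C(=O)OC
F3 | step 4 | methyl (7R)-7-[(1R,2R)-2-(diethoxymethyl)cyclopropyl]-7-hydroxyheptanoate | CCOC(OCC)[C@@H]1C[C@H]1[C@H](O)CCCCCC(=O)OC
F4 | step 4 | (7R)-7-[(1R,2R)-2-(diethoxymethyl)cyclopropyl]-7-hydroxyheptanoic acid | CCOC(OCC)[C@@H]1C[C@H]1[C@H](O)CCCCCC(=O)O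
F5 | step 7 | (5Z,8Z)-undeca-5,8-dien-1-yn-3-ol (racemic) | CC/C=C\C/C=C\CC(O)C#C
F6 | step 7 | (3S,5Z,8Z)-undeca-5,8-dien-1-yn-3-yl acetate | CC/C=C\C/C=C\C[C@H](OC(C)=O)C#C
F7 | step 7 | (3S,5Z,8Z)-undeca-5,8-dien-1-yn-3-ol | CC/C=C\C/C=C\C[C@H](O)C#C
F8 | step 10 | (8R)-8-{(1R,2R)-2-[(2E,4S,6Z,9Z)-4-(tert-butyldimethylsilyloxy)-1-hydroxydodeca-2,6,9-trien-1-yl]cyclopropyl}oxocan-2-one (mixture of C11 epimers) | CC/C=C\C/C=C\C[C@H](O[Si](C)(C)C(C)(C)C)/C=C/C(O)[C@@H]1C[C@H]1[C@H]1CCCCCC(=O)O1
F9 | step 10 | (8R)-8-{(1R,2R)-2-[(2E,4S,6Z,9Z)-4-(tert-butyldimethylsilyloxy)dodeca-2,6,9-trienoyl]cyclopropyl}oxocan-2-one | CC/C=C\C/C=C\C[C@H](O[Si](C)(C)C(C)(C)C)/C=C/C(=O)[C@@H]1C[C@H]1[C@H]1CCCCCC(=O)O1
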